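**Plan**
- Retrosynthesis: the two acetates come off first. Then C6–C7, C11–C12 and C12–O6 are cut together, which opens the butenolide and the ten-membered ring C1–C10 to an open-chain bis-epoxy ynal (germacrane numbering).
- Enabling feature: the lactone O6–C6–C7=C11–C12(=O) is fused on ring bond C6–C7 and its alkene C7=C11 is exocyclic to the carbocycle. A C6 aldehyde, the alkyne C7≡C11 of a 2-butyne-1,4-diol unit (C13–C11≡C7–C8) and carbon monoxide (C12) therefore account for every butenolide atom.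
- Further cuts: both epoxides back to the 1(10)Z,4E-diene; C8–C9 (allylboration of an ynal); C1–C10 (lithiation–borylation of a geraniol-derived carbamate with an isopropenylboronate).
- Forward order: C1–C6 unit from geraniol, then C1–C10, then C8–C9 (full chain), then the 4,5-epoxide, then the 1,10-epoxide, then carbocycle and butenolide in one step, then the diacetate.
- Stereochemistry: the boron-bearing C1 centre comes from (+)-sparteine and is transferred through a chair allylboration to C8 (S) and to the Z alkene. C4/C5 come from Sharpless epoxidation (D-tartrate), C1/C10 from Shi epoxidation (D-fructose ketone), and C6 from the C5 epoxide in the ring closure.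

Key step: step 13

Remark: germacrane numbering (C1–C15) is used for all chain and ring carbons; tert-butyldimethyl(prop-2-yn-1-yloxy)silane (one silylation from propargyl alcohol) and isopropenylboronic acid pinacol ester are taken as purchased materials.

**Route**

Step 1
Reactants: 1 geraniol
Product: 2 geranyl 4-methoxybenzyl ether
Conditions: NaH, 4-methoxybenzyl chloride, Bu4NI (cat.), THF/DMF, 0 to 23 °C
Reagents that add atoms: 4-methoxybenzyl chloride, COc1ccc(CCl)cc1
Why: Williamson etherification of the allylic alkoxide gives a C6–O protecting group that should tolerate peracid, hydride and s-BuLi at −78 °C and can later be removed oxidatively beside silyl ethers.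

Step 2
Reactants: 2 geranyl 4-methoxybenzyl ether
Product: 4 (4E)-6-[(4-methoxybenzyl)oxy]-4-methylhex-4-enal, via 6,7-epoxide 3 (not isolated)
Conditions: mCPBA, CH2Cl2, −20 °C; then H5IO6, THF/H2O, 0 °C
Reagents that add atoms: 3-chloroperoxybenzoic acid, OOC(=O)c1cccc(Cl)c1
Why: Prilezhaev epoxidation should take the electron-rich terminal alkene in preference to the 2,3-alkene deactivated by the allylic ether oxygen, and periodic acid then hydrolyses the epoxide and cleaves the glycol (Malaprade-type cleavage) to the C1 aldehyde with loss of acetone.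

Step 3
Reactants: 4 (4E)-6-[(4-methoxybenzyl)oxy]-4-methylhex-4-enal
Product: 5 (4E)-6-[(4-methoxybenzyl)oxy]-4-methylhex-4-en-1-ol
Conditions: NaBH4, MeOH, 0 °C
Reagents that add atoms: none
Why: Borohydride reduction of the aldehyde is chemoselective beside the trisubstituted alkene and the benzylic ether.

Step 4
Reactants: 5 (4E)-6-[(4-methoxybenzyl)oxy]-4-methylhex-4-en-1-ol
Product: 6 (4E)-6-[(4-methoxybenzyl)oxy]-4-methylhex-4-en-1-yl N,N-diisopropylcarbamate
Conditions: i-Pr2NCOCl, Et3N, CH2Cl2, reflux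
Reagents that add atoms: N,N-diisopropylcarbamoyl chloride, CC(C)N(C(C)C)C(Cl)=O
Why: O-Carbamoylation (acyl substitution) installs the hindered carbamate that directs and stabilises the α-lithiation of C1 in step 6.

Step 5
Reactants: 7 tert-butyldimethyl(prop-2-yn-1-yloxy)silane
Product: 9 4-[(tert-butyldimethylsilyl)oxy]but-2-ynal, via lithium acetylide 8 (not isolated)
Conditions: n-BuLi, THF, −78 °C; DMF, −78 to 0 °C; inverse quench into 10 % aq. KH2PO4
Reagents that add atoms: N,N-dimethylformamide, CN(C)C=O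
Why: Formylation of the lithium acetylide with DMF gives the ynal that carries C13, C11, C7 and C8, the buffered inverse quench keeping liberated dimethylamine from adding to the product.

Step 6
Reactants: 6 (4E)-6-[(4-methoxybenzyl)oxy]-4-methylhex-4-en-1-yl N,N-diisopropylcarbamate
Product: 12 2-[(3S,6E)-8-[(4-methoxybenzyl)oxy]-2,6-dimethylocta-1,6-dien-3-yl]-4,4,5,5-tetramethyl-1,3,2-dioxaborolane, via lithiated carbamate 10 (not isolated), via lithium boronate complex 11 (not isolated)
Conditions: s-BuLi, (+)-sparteine, Et2O, −78 °C, 5 h; isopropenylboronic acid pinacol ester, −78 °C, 1 h; then reflux, 16 h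
Reagents that add atoms: isopropenylboronic acid pinacol ester, CC(=C)B1OC(C)(C)C(C)(C)O1
Why: Sparteine-mediated asymmetric α-lithiation of the carbamate (removal of the pro-R hydrogen with (+)-sparteine), borylation with retention and 1,2-metallate rearrangement with inversion (lithiation–borylation) should form the C1–C10 bond and set the boron-bearing C1 centre as S.

Step 7
Reactants: 12 2-[(3S,6E)-8-[(4-methoxybenzyl)oxy]-2,6-dimethylocta-1,6-dien-3-yl]-4,4,5,5-tetramethyl-1,3,2-dioxaborolane; 9 4-[(tert-butyldimethylsilyl)oxy]but-2-ynal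
Product: 13 (2E,6Z,9S)-12-[(tert-butyldimethylsilyl)oxy]-1-[(4-methoxybenzyl)oxy]-3,7-dimethyldodeca-2,6-dien-10-yn-9-ol
Conditions: toluene, −78 to 23 °C; aq. NaHCO3 work-up
Reagents that add atoms: none
Why: Allylboration through a closed chair (Zimmerman–Traxler) transition state, with the ynal substituent equatorial and the α-substituent held axial by allylic 1,2-strain against the 2-methyl group, should form C8–C9, give the 1(10)Z alkene and transfer the C1 boron configuration to the new carbinol centre as 8S.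

Step 8
Reactants: 13 (2E,6Z,9S)-12-[(tert-butyldimethylsilyl)oxy]-1-[(4-methoxybenzyl)oxy]-3,7-dimethyldodeca-2,6-dien-10-yn-9-ol
Product: 14 (2E,6Z,9S)-9,12-bis[(tert-butyldimethylsilyl)oxy]-1-[(4-methoxybenzyl)oxy]-3,7-dimethyldodeca-2,6-dien-10-yne
Conditions: TBSCl, imidazole, DMF, 23 °C
Reagents that add atoms: tert-butyldimethylsilyl chloride, CC(C)(C)[Si](C)(C)Cl
Why: Silylation of the secondary propargylic alcohol protects O8 as an ether that should not ionise under low-valent metals.

Step 9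
Reactants: 14 (2E,6Z,9S)-9,12-bis[(tert-butyldimethylsilyl)oxy]-1-[(4-methoxybenzyl)oxy]-3,7-dimethyldodeca-2,6-dien-10-yne
Product: 15 (2E,6Z,9S)-9,12-bis[(tert-butyldimethylsilyl)oxy]-3,7-dimethyldodeca-2,6-dien-10-yn-1-ol
Conditions: DDQ, CH2Cl2/pH 7 phosphate buffer, 0 °C
Reagents that add atoms: none
Why: Oxidative cleavage of the 4-methoxybenzyl ether by DDQ (hydride abstraction, then hydrolysis of the oxocarbenium ion) frees the C6 allylic alcohol and leaves silyl ethers, alkyne and alkenes untouched.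

Step 10
Reactants: 15 (2E,6Z,9S)-9,12-bis[(tert-butyldimethylsilyl)oxy]-3,7-dimethyldodeca-2,6-dien-10-yn-1-ol
Product: 16 {(2R,3R)-3-[(3Z,6S)-6,9-bis[(tert-butyldimethylsilyl)oxy]-4-methylnon-3-en-7-yn-1-yl]-3-methyloxiran-2-yl}methanol
Conditions: Ti(OiPr)4 (cat.), D-(−)-diethyl tartrate, t-BuOOH, 4 Å molecular sieves, CH2Cl2, −20 °C
Reagents that add atoms: tert-butyl hydroperoxide, CC(C)(C)OO
Why: Sharpless asymmetric epoxidation acts only on the allylic alcohol and, with D-(−)-diethyl tartrate, should give the (2R,3R)-epoxy alcohol (4R,5R in germacrane numbering), the mirror image of the 2S,3S product that geraniol gives with the L-tartrate.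

Step 11
Reactants: 16 {(2R,3R)-3-[(3Z,6S)-6,9-bis[(tert-butyldimethylsilyl)oxy]-4-methylnon-3-en-7-yn-1-yl]-3-methyloxiran-2-yl}methanol
Product: 17 bis-epoxy alcohol: [(2R,3R)-3-(2-{(2R,3S)-3-[(2S)-2,5-bis[(tert-butyldimethylsilyl)oxy]pent-3-yn-1-yl]-3-methyloxiran-2-yl}ethyl)-3-methyloxiran-2-yl]methanol
Conditions: Shi ketone from D-fructose (0.3 equiv.), KHSO5 (as 2KHSO5·KHSO4·K2SO4), K2CO3, Bu4NHSO4, MeCN/CH2(OMe)2, aq. Na2B4O7/Na2EDTA buffer, 0 °C
Reagents that add atoms: potassium peroxymonosulfate, [K+].[O-]S(=O)(=O)OO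
Why: Shi asymmetric epoxidation by the chiral dioxirane through the spiro transition state is reagent-controlled and should place oxygen on the face of the Z-trisubstituted alkene that gives the cis-epoxide 1R,10S, any minor diastereomer being separable because C4, C5 and C8 are already fixed.

Step 12
Reactants: 17 bis-epoxy alcohol
Product: 18 bis-epoxy ynal: (2S,3R)-3-(2-{(2R,3S)-3-[(2S)-2,5-bis[(tert-butyldimethylsilyl)oxy]pent-3-yn-1-yl]-3-methyloxiran-2-yl}ethyl)-3-methyloxirane-2-carbaldehyde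
Conditions: TEMPO (cat.), PhI(OAc)2, CH2Cl2, 23 °C
Reagents that add atoms: none
Why: Oxoammonium oxidation (TEMPO with PhI(OAc)2) should stop at the α,β-epoxy aldehyde and cannot epimerise C5, which is not enolisable within the oxirane.

Step 13
Reactants: 18 bis-epoxy ynal
Product: 19 (1R,4R,5R,6S,8S,10S)-8,13-bis[(tert-butyldimethylsilyl)oxy]-1,10:4,5-diepoxygermacr-7(11)-en-12,6-olide
Conditions: Mo(CO)6 (1.5 equiv.), DMSO (10 equiv.), toluene, 100 °C, slow addition of 18 to a final 0.002 M
Reagents that add atoms: molybdenum hexacarbonyl (one CO becomes C12 and its oxygen), [Mo].[C-]#[O+].[C-]#[O+].[C-]#[O+].[C-]#[O+].[C-]#[O+].[C-]#[O+]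
Why: Proposed new method: zerovalent molybdenum generated from Mo(CO)6 and DMSO is expected to bind the C7≡C11 alkyne and the C6 aldehyde and couple them oxidatively to an oxamolybdacyclopentene (C6–C7 bond, metal on O6 and C11), after which CO inserts into the Mo–C11 bond and C–O reductive elimination forms C12–O6; the closest known reaction type is the hetero-Pauson–Khand cyclocarbonylation of 1,6- and 1,7-ynals to fused butenolides with Mo(CO)6/DMSO or catalytic Ru3(CO)12, here stretched to an eight-atom tether. The ten-membered carbocycle closes in the oxidative coupling, a 10-exo-dig attack of C7 on the aldehyde carbon that leaves C11 and O6 outside the new ring and on the metal, and the butenolide closes afterwards by migratory CO insertion and five-membered C–O reductive elimination from the acyl oxametallacycle. C6 is the only new stereocentre and must be S, which requires C7 to be delivered to the aldehyde face syn to the C5 epoxide oxygen, the epoxide oxygen acting as a second donor on molybdenum (chelation-type control by the 5S centre), whereas the open Felkin–Anh mode would give the 6R epimer. The step needs alkyne–aldehyde coupling to win over propargylic C–O ionisation, epoxide deoxygenation and intermolecular coupling, and silyl instead of acyl groups on O8 and O13, the activated α,β-epoxy aldehyde, the turn imposed by the cis-1,10-epoxide and slow addition at high dilution are chosen to secure this.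

Step 14
Reactants: 19 (1R,4R,5R,6S,8S,10S)-8,13-bis[(tert-butyldimethylsilyl)oxy]-1,10:4,5-diepoxygermacr-7(11)-en-12,6-olide
Product: 20 (1R,4R,5R,6S,8S,10S)-8,13-dihydroxy-1,10:4,5-diepoxygermacr-7(11)-en-12,6-olide
Conditions: HF·pyridine, pyridine, THF, 0 to 23 °C
Reagents that add atoms: none
Why: Fluoride-mediated desilylation with pyridine-buffered HF·pyridine should remove both silyl ethers under conditions that trisubstituted epoxides and butenolides generally tolerate.

Step 15
Reactants: 20 (1R,4R,5R,6S,8S,10S)-8,13-dihydroxy-1,10:4,5-diepoxygermacr-7(11)-en-12,6-olide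
Product: 21 CNP0271844.2: (1R,4R,5R,6S,8S,10S)-8,13-diacetoxy-1,10:4,5-diepoxygermacr-7(11)-en-12,6-olide
Conditions: Ac2O, pyridine, DMAP (cat.), CH2Cl2, 0 to 23 °C
Reagents that add atoms: acetic anhydride, CC(=O)OC(C)=O
Why: DMAP-catalysed acylation of the primary C13 and secondary C8 alcohols gives the diacetate without touching the epoxides, the lactone or any stereocentre.

**Compound list**

1 | geraniol, (2E)-3,7-dimethylocta-2,6-dien-1-ol | CC(C)=CCC/C(C)=C/CO | starting material
2 | geranyl 4-methoxybenzyl ether | CC(C)=CCC/C(C)=C/COCc1ccc(OC)cc1 | intermediate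
3 | 6,7-epoxide of 2 (racemic) | CC1(C)OC1CC/C(C)=C/COCc1ccc(OC)cc1 | intermediate (not isolated)
4 | (4E)-6-[(4-methoxybenzyl)oxy]-4-methylhex-4-enal | O=CCC/C(C)=C/COCc1ccc(OC)cc1 | intermediate
5 | (4E)-6-[(4-methoxybenzyl)oxy]-4-methylhex-4-en-1-ol | OCCC/C(C)=C/COCc1ccc(OC)cc1 | intermediate
6 | (4E)-6-[(4-methoxybenzyl)oxy]-4-methylhex-4-en-1-yl N,N-diisopropylcarbamate | CC(C)N(C(C)C)C(=O)OCCC/C(C)=C/COCc1ccc(OC)cc1 | intermediate
7 | tert-butyldimethyl(prop-2-yn-1-yloxy)silane | C#CCO[Si](C)(C)C(C)(C)C | starting material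
8 | lithium acetylide of 7 | [Li]C#CCO[Si](C)(C)C(C)(C)C | intermediate (not isolated)
9 | 4-[(tert-butyldimethylsilyl)oxy]but-2-ynal | O=CC#CCO[Si](C)(C)C(C)(C)C | intermediate
10 | (1R)-1-lithio derivative of carbamate 6 (sparteine complex) | [Li][C@@H](OC(=O)N(C(C)C)C(C)C)CC/C(C)=C/COCc1ccc(OC)cc1 | intermediate (not isolated)
11 | lithium boronate complex from 10 and isopropenylboronic acid pinacol ester (carbinol carbon R) | [Li+].CC(=C)[B-]1(OC(C)(C)C(C)(C)O1)[C@@H](OC(=O)N(C(C)C)C(C)C)CC/C(C)=C/COCc1ccc(OC)cc1 | intermediate (not isolated)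
12 | 2-[(3S,6E)-8-[(4-methoxybenzyl)oxy]-2,6-dimethylocta-1,6-dien-3-yl]-4,4,5,5-tetramethyl-1,3,2-dioxaborolane | CC(=C)[C@@H](B1OC(C)(C)C(C)(C)O1)CC/C(C)=C/COCc1ccc(OC)cc1 | intermediate
13 | (2E,6Z,9S)-12-[(tert-butyldimethylsilyl)oxy]-1-[(4-methoxybenzyl)oxy]-3,7-dimethyldodeca-2,6-dien-10-yn-9-ol | CC(C)(C)[Si](C)(C)OCC#C[C@@H](O)C/C(C)=C\CC/C(C)=C/COCc1ccc(OC)cc1 | intermediate
14 | (2E,6Z,9S)-9,12-bis[(tert-butyldimethylsilyl)oxy]-1-[(4-methoxybenzyl)oxy]-3,7-dimethyldodeca-2,6-dien-10-yne | CC(C)(C)[Si](C)(C)OCC#C[C@@H](O[Si](C)(C)C(C)(C)C)C/C(C)=C\CC/C(C)=C/COCc1ccc(OC)cc1 | intermediate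
15 | (2E,6Z,9S)-9,12-bis[(tert-butyldimethylsilyl)oxy]-3,7-dimethyldodeca-2,6-dien-10-yn-1-ol | CC(C)(C)[Si](C)(C)OCC#C[C@@H](O[Si](C)(C)C(C)(C)C)C/C(C)=C\CC/C(C)=C/CO | intermediate
16 | {(2R,3R)-3-[(3Z,6S)-6,9-bis[(tert-butyldimethylsilyl)oxy]-4-methylnon-3-en-7-yn-1-yl]-3-methyloxiran-2-yl}methanol | CC(C)(C)[Si](C)(C)OCC#C[C@@H](O[Si](C)(C)C(C)(C)C)C/C(C)=C\CC[C@@]1(C)O[C@@H]1CO | intermediate
17 | [(2R,3R)-3-(2-{(2R,3S)-3-[(2S)-2,5-bis[(tert-butyldimethylsilyl)oxy]pent-3-yn-1-yl]-3-methyloxiran-2-yl}ethyl)-3-methyloxiran-2-yl]methanol | CC(C)(C)[Si](C)(C)OCC#C[C@@H](O[Si](C)(C)C(C)(C)C)C[C@]1(C)O[C@@H]1CC[C@@]1(C)O[C@@H]1CO | intermediate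
18 | (2S,3R)-3-(2-{(2R,3S)-3-[(2S)-2,5-bis[(tert-butyldimethylsilyl)oxy]pent-3-yn-1-yl]-3-methyloxiran-2-yl}ethyl)-3-methyloxirane-2-carbaldehyde | CC(C)(C)[Si](C)(C)OCC#C[C@@H](O[Si](C)(C)C(C)(C)C)C[C@]1(C)O[C@@H]1CC[C@@]1(C)O[C@@H]1C=O | intermediate
19 | (1R,4R,5R,6S,8S,10S)-8,13-bis[(tert-butyldimethylsilyl)oxy]-1,10:4,5-diepoxygermacr-7(11)-en-12,6-olide | CC(C)(C)[Si](C)(C)OCC1=C2[C@@H](O[Si](C)(C)C(C)(C)C)C[C@]3(C)O[C@@H]3CC[C@@]3(C)O[C@@H]3[C@H]2OC1=O | intermediate
20 | (1R,4R,5R,6S,8S,10S)-8,13-dihydroxy-1,10:4,5-diepoxygermacr-7(11)-en-12,6-olide | OCC1=C2[C@@H](O)C[C@]3(C)O[C@@H]3CC[C@@]3(C)O[C@@H]3[C@H]2OC1=O | intermediate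
21 | CNP0271844.2, (1R,4R,5R,6S,8S,10S)-8,13-diacetoxy-1,10:4,5-diepoxygermacr-7(11)-en-12,6-olide | CC(=O)OCC1=C2[C@@H](OC(C)=O)C[C@]3(C)O[C@@H]3CC[C@@]3(C)O[C@@H]3[C@H]2OC1=O | target

**Count**

Total steps: 15. Longest linear sequence: 14 steps (geraniol 1 to target 21; step 5 is the one-step side branch).

**Steps most likely to fail**

1. Step 13 (the proposed new method). The oxidative coupling across the eight-atom tether may be outrun by oligomerisation, by loss of a propargylic silyloxy group or by deoxygenation of an epoxide by low-valent molybdenum. The aldehyde face may also be taken in the Felkin–Anh sense.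
Fallback (known chemistry, separate C–C closure by an organochromium reagent): it sets out from boronate 12 and comes back at 19.
- 12 is added to ethyl glyoxylate in place of 9 (same chair) to give ethyl (2S,4Z,8E)-2-hydroxy-10-[(4-methoxybenzyl)oxy]-4,8-dimethyldeca-4,8-dienoate F1, which is silylated (TBSCl, imidazole) to its tert-butyldimethylsilyl ether F2.
- Crossed Claisen condensation of F2 with the lithium enolate of methyl 3-[(tert-butyldimethylsilyl)oxy]propanoate (LiN(iPr)2, THF, −78 °C) should give the β-keto ester F3, which already carries C11, C12 and C13.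
- Chelation-controlled O-sulfonylation (LiOTf, Et3N, Tf2O, CH2Cl2) should give the Z-enol triflate F4, with the triflate on C7 cis to the ester.
- The operations of steps 9 to 12 then follow: DDQ to the allylic alcohol F5, Sharpless epoxidation with D-(−)-diethyl tartrate to the 4R,5R-epoxy alcohol F6, Shi epoxidation to the bis-epoxy alcohol F7, and TEMPO/PhI(OAc)2 to the bis-epoxy aldehyde F8.
- Intramolecular Nozaki–Hiyama–Kishi reaction of F8 (CrCl2, catalytic NiCl2, DMSO/THF, high dilution) forms C6–C7 from the alkenyl triflate and the aldehyde. Chromium-mediated closure of this bond is the established way to ten-membered germacranolide carbocycles. The chromium alkoxide should lactonise onto the cis ester and give 19 directly.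
- A 6R hydroxy ester, if it prevailed, would be closed with inversion by Mitsunobu lactonisation after saponification.

2. Step 7. The α-substituent of the boronate may not be held axial cleanly, which would erode both the Z geometry and the transfer of configuration to C8. The ynal may also polymerise before it is consumed.
Fallback (alkene geometry from an iodo-olefination, C8 from a reagent-controlled ketone reduction): it sets out from aldehyde 4 and comes back at 13.
- Stork–Zhao-type olefination of 4 with Ph3P=C(I)CH3 (from (1-iodoethyl)triphenylphosphonium iodide and NaN(SiMe3)2, THF, −78 °C) should give the Z-iodoalkene 1-({[(2E,6Z)-7-iodo-3-methylocta-2,6-dien-1-yl]oxy}methyl)-4-methoxybenzene F9.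
- Negishi coupling of F9 with the Reformatsky reagent BrZnCH2CO2Et (Pd(PPh3)4, THF) gives, with retention, ethyl (3Z,7E)-9-[(4-methoxybenzyl)oxy]-3,7-dimethylnona-3,7-dienoate F10.
- Addition of lithium acetylide 8 in the presence of BF3·OEt2 at −78 °C gives the ynone (2E,6Z)-12-[(tert-butyldimethylsilyl)oxy]-1-[(4-methoxybenzyl)oxy]-3,7-dimethyldodeca-2,6-dien-10-yn-9-one F11.
- Midland reduction with (S)-Alpine-Borane (B-isopinocampheyl-9-borabicyclo[3.3.1]nonane from (−)-α-pinene) under neutral conditions, which spare the β,γ-alkene, should give 13 with the 9S configuration.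

3. Step 6. Deprotonation next to the allylic ether oxygen may compete with the carbamate-directed lithiation, and the 1,2-migration of the boronate complex may be slow enough for it to revert.
Fallback (catalytic asymmetric allylic borylation in place of organolithium chemistry): it sets out from aldehyde 4 and comes back at 12.
- Wittig olefination of 4 with Ph3P=C(CH3)CO2Et gives ethyl (2E,6E)-8-[(4-methoxybenzyl)oxy]-2,6-dimethylocta-2,6-dienoate F12.
- i-Bu2AlH gives the allylic alcohol (2E,6E)-8-[(4-methoxybenzyl)oxy]-2,6-dimethylocta-2,6-dien-1-ol F13.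
- Methyl chloroformate and pyridine give the methyl carbonate F14.
- Copper-catalysed enantioselective SN2′ borylation (CuCl, KOtBu, B2pin2, THF, with a C2-symmetric bisphosphine such as QuinoxP* in the enantiomeric form that gives the S product) should place boron on C1 with shift of the alkene to the C10=C9 methylene and so give 12.

Further compounds
F1 | step 13 | ethyl (2S,4Z,8E)-2-hydroxy-10-[(4-methoxybenzyl)oxy]-4,8-dimethyldeca-4,8-dienoate | CCOC(=O)[C@@H](O)C/C(C)=C\CC/C(C)=C/COCc1ccc(OC)cc1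
F2 | step 13 | ethyl (2S,4Z,8E)-2-[(tert-butyldimethylsilyl)oxy]-10-[(4-methoxybenzyl)oxy]-4,8-dimethyldeca-4,8-dienoate | CCOC(=O)[C@@H](O[Si](C)(C)C(C)(C)C)C/C(C)=C\CC/C(C)=C/COCc1ccc(OC)cc1
F3 | step 13 | methyl (4S,6Z,10E)-4-[(tert-butyldimethylsilyl)oxy]-2-{[(tert-butyldimethylsilyl)oxy]methyl}-12-[(4-methoxybenzyl)oxy]-6,10-dimethyl-3-oxododeca-6,10-dienoate (both C2 epimers) | COC(=O)C(CO[Si](C)(C)C(C)(C)C)C(=O)[C@@H](O[Si](C)(C)C(C)(C)C)C/C(C)=C\CC/C(C)=C/COCc1ccc(OC)cc1
F4 | step 13 | methyl (2Z,4S,6Z,10E)-4-[(tert-butyldimethylsilyl)oxy]-2-{[(tert-butyldimethylsilyl)oxy]methyl}-12-[(4-methoxybenzyl)oxy]-6,10-dimethyl-3-{[(trifluoromethyl)sulfonyl]oxy}dodeca-2,6,10-trienoate | COC(=O)/C(CO[Si](C)(C)C(C)(C)C)=C(\OS(=O)(=O)C(F)(F)F)[C@@H](O[Si](C)(C)C(C)(C)C)C/C(C)=C\CC/C(C)=C/COCc1ccc(OC)cc1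
F5 | step 13 | 12-hydroxy compound from F4 (4-methoxybenzyl group removed) | COC(=O)/C(CO[Si](C)(C)C(C)(C)C)=C(\OS(=O)(=O)C(F)(F)F)[C@@H](O[Si](C)(C)C(C)(C)C)C/C(C)=C\CC/C(C)=C/CO
F6 | step 13 | 4R,5R-epoxy alcohol from F5 (germacrane numbering) | COC(=O)/C(CO[Si](C)(C)C(C)(C)C)=C(\OS(=O)(=O)C(F)(F)F)[C@@H](O[Si](C)(C)C(C)(C)C)C/C(C)=C\CC[C@@]1(C)O[C@@H]1CO
F7 | step 13 | (1R,10S):(4R,5R)-bis-epoxy alcohol from F6 | COC(=O)/C(CO[Si](C)(C)C(C)(C)C)=C(\OS(=O)(=O)C(F)(F)F)[C@@H](O[Si](C)(C)C(C)(C)C)C[C@]1(C)O[C@@H]1CC[C@@]1(C)O[C@@H]1CO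
F8 | step 13 | bis-epoxy aldehyde from F7 (C6 aldehyde, C7 enol triflate, C12 methyl ester) | COC(=O)/C(CO[Si](C)(C)C(C)(C)C)=C(\OS(=O)(=O)C(F)(F)F)[C@@H](O[Si](C)(C)C(C)(C)C)C[C@]1(C)O[C@@H]1CC[C@@]1(C)O[C@@H]1C=O
F9 | step 7 | 1-({[(2E,6Z)-7-iodo-3-methylocta-2,6-dien-1-yl]oxy}methyl)-4-methoxybenzene | C/C(I)=C/CC/C(C)=C/COCc1ccc(OC)cc1
F10 | step 7 | ethyl (3Z,7E)-9-[(4-methoxybenzyl)oxy]-3,7-dimethylnona-3,7-dienoate | CCOC(=O)C/C(C)=C\CC/C(C)=C/COCc1ccc(OC)cc1
F11 | step 7 | (2E,6Z)-12-[(tert-butyldimethylsilyl)oxy]-1-[(4-methoxybenzyl)oxy]-3,7-dimethyldodeca-2,6-dien-10-yn-9-one | CC(C)(C)[Si](C)(C)OCC#CC(=O)C/C(C)=C\CC/C(C)=C/COCc1ccc(OC)cc1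
F12 | step 6 | ethyl (2E,6E)-8-[(4-methoxybenzyl)oxy]-2,6-dimethylocta-2,6-dienoate | CCOC(=O)/C(C)=C/CC/C(C)=C/COCc1ccc(OC)cc1
F13 | step 6 | (2E,6E)-8-[(4-methoxybenzyl)oxy]-2,6-dimethylocta-2,6-dien-1-ol | OC/C(C)=C/CC/C(C)=C/COCc1ccc(OC)cc1
F14 | step 6 | (2E,6E)-8-[(4-methoxybenzyl)oxy]-2,6-dimethylocta-2,6-dien-1-yl methyl carbonate | COC(=O)OC/C(C)=C/CC/C(C)=C/COCc1ccc(OC)cc1
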